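The readings are calculated for an exercise, and the scatter is random.

You can begin with an easy sum: target plus over-reaction product is the electrophile that has reacted.

| flask | electrophile | nucleophile | remark | time |
|---|---|---|---|---|
| violet | 0.037 M | 0.074 M | run made earlier |  |
| amber | 0.15 M | 0.074 M | run made earlier |  |
| flask | 0.074 M | 0.0740 M |  | 5.0 min |

- violet (time / min: target / %, over-reaction product / %): 1.33: 15.5, 15.1; 2.50: 12.4, 31.6; 4.00: 8.4, 47.6; 5.00: 6.6, 55.1; 6.00: 5.2, 60.7
- amber (time / min: target / %, over-reaction product / %): 1.33: 8.5, 10.4; 2.50: 4.5, 18.5; 4.00: 2.1, 24.2; 5.00: 1.0, 25.0; 6.00: 0.6, 25.0

(readings scatter by 0.3 percentage points)

- the reaction counts as stopped when no species that holds the electrophile changes by six tenths of a point or more over the second half of the time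

* why nothing more happens at 5.0 min, or that something still does (all of the electrophile has reacted / the nucleophile has run out first / forward and back rates have come level / it is still moving)
* how much target there is at 5.0 min, in percent of the electrophile charged
* how much over-reaction product there is at 5.0 min, in percent of the electrophile charged

What does reacted electrophile cost in nucleophile? Call the nucleophile spent per electrophile reacted the price: in the amber run, where the over-reaction product stands level, the nucleophile charge over the electrophile reacted gives 1.93, so take two.

Does that survive a test? The violet run holds twice as much nucleophile as electrophile, so at that price reacted over unreacted electrophile should grow in step with time. It reads 0.786 at 2.50 min and 1.61 at 5.00 min, twice the first, and the slope gives a rate constant of 4.35 /M/min.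

Has this flask stopped? At equal charges the nucleophile is the limiting reagent, and for as long as that price holds its charge pays for 51.9% of the electrophile, less than the whole charge. Electrophile left over nucleophile left, each as a share of its charge, grows exponentially with rate constant times charge times time, an exponent of 1.61 at 5.0 min, which makes that ratio 5.00. My reckoning therefore puts 44.5% reacted, up 8.9 percentage points since 2.50 min, so it still moves.

How much is target? The violet run shows target used at 1.03 /min. Supply is 0.0199 /min and falling at 0.394 /min, so making over using drifts to 0.617. That gives target 3.14% and over-reaction product 41.4%.

The forecast says it is still moving, with target 3.4% and over-reaction product 42.5%, the latter above mine: “Nucleophile remains”.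

The flask gives it is still moving, target 3.48%, over-reaction product 41.1%.

    electrophile + nucleophile → acid set free + target (k = 4.30 /M/min)
    nucleophile + acid set free ⇌ protonated nucleophile, settled at all times (K = 4700 /M)
    target → over-reaction product (k = 1.00 /min)

In this flask the first step ran through the whole 5.0 min while free nucleophile fell to 11.9% of its charge, and protonated nucleophile reached 0.0322 M against 0.0330 M of electrophile reacted, which is where the second nucleophile of the price stood. Reacted electrophile was then 44.6%, at a price of 1.98 against the 1.93 read from the amber run. The same flask read at 50.0 min had 57.7% reacted, past the 51.9%, with acid set free at 0.0120 M, free nucleophile at 0.738% of its charge and the price at 1.72.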